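# Proposed synthesis of 3,5-dihydroxy-7,8,3',4',5'-pentamethoxyflavone through a 4-benzyloxyisoxazole

## Analysis of the target

Target 18 (C20H20O9) is a flavonol: a 4H-chromen-4-one in which ring A (C4a to C8a) is fused to the pyranone ring C (O1, C2, C3, C4), with ring B, a 3,4,5-trimethoxyphenyl group, on C2. It has no stereocentre, so the whole problem is one of regiochemistry. Seven oxygens sit on the periphery: five methyl ethers (C7, C8, C3', C4', C5') and two free hydroxyls (C3 and C5), both hydrogen-bonded to the C4 carbonyl. Ring A is 1,2,3,5-tetraoxygenated, and the two oxygens flanking C4a are not equivalent: the one next to the C8 methoxy group must become O1 and the other the free 5-hydroxyl. A mistake there gives the 5,6,7-isomer, and hot strong acid can interconvert the two patterns by ring opening and reclosure (Wessely–Moser). The sensitive groups are the 3-hydroxy-4-pyranone, which oxidises in base and binds metals, and the doubly flanked methyl ethers at C8 and C4', which are the first to be lost under forcing Lewis-acid conditions. The hard part is to build the C4–C3–C2 unit, which carries oxygen on every carbon, and to join it to ring A through the correct oxygen. The strategy rests on that chain, C4(=O)–C3(OH)–C2(–O1): a 4-alkoxyisoxazole holds the same three carbons at the same oxidation level, with nitrogen standing in for the C4 oxygen, a benzyl ether on C3 and the ring oxygen on C2.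

## Retrosynthetic reasoning

**18 to 17 (O–CH3 bond at C5).** The target is traced back to its 5-O-methyl ether 17. Throughout the route, the two oxygens ortho to the carbon that becomes C4a are told apart by their protecting groups: the future O1 is a benzyl ether, the future 5-hydroxyl a methyl ether. Once ring C exists, the C5 methoxy group is the only ether peri to the C4 carbonyl, so the forward step is a chelation-directed cleavage that must leave the other five methyl ethers alone.

**17 to 15 (O1–C2 bond, C4=O exchanged for C=N).** Opening ring C at O1–C2 and writing the C4 carbonyl as its nitrogen analogue leads to amino enone 16, the product of reductive N–O cleavage of isoxazole 15. The cut is made here because the isoxazole is inert to the chemistry needed before it, and because one hydrogenolysis can break the N–O bond and both benzyl ethers. The forward reaction must free the single ortho phenol, let it add to the aroyl carbon (future C2), and hydrolyse the nitrogen off C4. The C2=C3 double bond of the flavone appears only after the hydrogenation.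

**15 to 6 and 13 (isoxazole C3–C4 and O–C5 bonds; flavone C4–C3 and O–C2).** Cutting both bonds divides the molecule into ring A carrying one carbon (nitrile oxide 6) and ring B carrying two (enamine 13), each from a simple arene. No other pair of cuts in the five-membered ring gives two fragments that already hold all seven oxygens in place. The forward cycloaddition must place the benzyloxy carbon of 13 on the carbon of the dipole; the polarity of the enamine dictates this. Cycloadduct 14 then loses amine 12 to become aromatic.

**6 to 5 to 4 (functional group changes at the one-carbon unit).** The dipole comes from aldoxime 5 by dehydrogenation and the oxime from aldehyde 4 by condensation. No skeletal bond is involved. The forward oxidation must not touch the activated C5–H of the very electron-rich ring.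

**4 to 3 to 2 to 1 (O–benzyl, O–methyl and aryl–CHO bonds).** Benzyl ether 4 comes from phenol 3, and 3 from tetramethyl ether 2 by cleavage of the one methyl ether wedged between the formyl group and a neighbouring methoxy group. Aldehyde 2 arises from symmetrical arene 1, whose two free positions are equivalent, so formylation is unambiguous. This order brings all four ring A oxygens in one commercial compound. The forward demethylation carries the regiochemical burden of the ring A series.

**13 to 11 and 12 (enamine C–N bond); 11 to 10 and 8 (aryl–carbonyl bond); 10 from 9; 8 from 7.** Enamine 13 is the condensation product of ketone 11 with amine 12. Ketone 11 has hydrogen on one α-carbon only, so a single regioisomer is possible. The 3,4,5-trimethoxy pattern cannot be acylated directly at the right position, so the aryl–carbonyl bond is made from aryllithium 10 (from bromide 9) and N-methoxy-N-methyl amide 8, itself from acid chloride 7.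

## Alternatives that were turned down

**Alternative 1:** Ring C is disconnected at O1–C2 with C3 carried as a carbon–iodine bond. In the forward step an electrophilic iodine reagent activates the triple bond of ynone A2, 3,4,5-trimethoxy-2-[3-(3,4,5-trimethoxyphenyl)prop-2-ynoyl]phenyl methanesulfonate. The ortho methoxy oxygen attacks the alkyne carbon bearing ring B in a 6-endo closure, the counter-ion removes the methyl group, and 3-iodochromone A1 results.
- In its favour: the chromone is reached quickly and convergently. Closure is unambiguous because the other ortho position carries a sulfonate. The 5-hydroxyl is later freed by sulfonate cleavage and not by Lewis-acid demethylation. On that last point it is stronger than the chosen route, which ends with a selective ether cleavage.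
- Against it: C3 arrives as C–I, so a carbon–oxygen bond must still be made on an electron-poor pyranone that nucleophilic oxygen bases open at C2. Electrophilic iodine can also attack the activated positions of rings A and B. The basic desulfonylation exposes a flavonol to base.
- Comparison: step count is similar or longer once the iodide-to-hydroxyl exchange is counted. The chosen route brings the C3 oxygen in from the start as a benzyl ether.

**Alternative 2:** Ring A is disconnected at C4a–C5 and grown on a preformed pyranone. Heating racemic cyclobutenone A4 opens the four-membered ring to a dienylketene, whose ketene carbon bonds to pyranone C5 in a 6π-electrocyclisation, giving 5,8-hydroquinone A3 after tautomerisation.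
- In its favour: the oxygen pattern of ring A follows from connectivity, not from selective ether cleavage. The 5-hydroxyl is born free, and its chelation should allow selective methylation of the 8-hydroxyl. On regiochemical certainty in ring A it is stronger than the chosen route.
- Against it: A4 requires a C6-metalated 2-aryl-3-alkoxy-4-pyranone, a carbanion on a ring that is itself an electrophile, and that pyranone needs its own multistep synthesis. A3 is an air-sensitive hydroquinone that oxidises readily to the quinone. Two further steps (methylation, acetal removal) follow.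
- Comparison: it is longer and its intermediates are more fragile. The chosen route uses two ordinary arenes and robust intermediates up to the isoxazole.

**Alternative 3:** Ring C is disconnected at C4–C4a. The acid A6, activated as a mixed anhydride with a perfluorinated acid anhydride, acylates the only free ortho position of its aryloxy ring and gives flavone A5.
- In its favour: closure cannot go to the wrong position, and both hydroxyls are benzyl ethers, so a single hydrogenolysis finishes the synthesis. That endgame is cleaner than the final demethylation of the chosen route.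
- Against it: A6 is a tetrasubstituted alkene with oxygen on both carbons and a required geometry (carboxyl cis to aryloxy). Adding a phenol to an arylpropiolate gives no α-oxygen, so the α-benzyloxy group needs a separate, uncertain step. The aryloxy partner, a tetraoxygenated phenol with one benzyl among methyl ethers, is not readily available. Strongly acidic acylium conditions threaten the benzyl ethers and can acylate the electron-rich ring B.
- Comparison: the difficulty moves into making the precursor. In the chosen route the precursors are made by standard reactions and the risk sits in one well-known type of cycloaddition.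

Key step: step 9

## Remark on the chemistry

Enamine 13 is drawn as the isomer with nitrogen and benzyloxy cis (Z). A mixture of double-bond isomers is acceptable, and cycloadduct 14 is racemic, because both sp3 centres of 14 disappear when pyrrolidine is eliminated.

## Route

**Step 1**
Reactants: 1 1,2,3,5-tetramethoxybenzene
Product: 2 2,3,4,6-tetramethoxybenzaldehyde
Conditions: POCl3, DMF, 0 °C → 65 °C; then ice-water
Reagents that add atoms: N,N-dimethylformamide, CN(C)C=O; water, O
Why: Vilsmeier–Haack formylation; the two free positions of 1 are equivalent and each is ortho or para to three methoxy groups, so the chloroiminium ion should attack there and hydrolysis should give one aldehyde.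

**Step 2**
Reactants: 2 2,3,4,6-tetramethoxybenzaldehyde
Product: 3 2-hydroxy-3,4,6-trimethoxybenzaldehyde
Conditions: BCl3 (1.1 equiv), CH2Cl2, −10 °C → rt; then H2O
Reagents that add atoms: none
Why: Chelation-directed ortho-demethylation: boron bridges the formyl oxygen and an ortho methoxy oxygen and chloride removes the methyl group. The C2 methoxy group, wedged between the formyl group and the C3 methoxy group, is twisted out of the ring plane, so its oxygen is the more basic and its cleavage relieves strain; one equivalent at low temperature should spare the C6 ether.

**Step 3**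
Reactants: 3 2-hydroxy-3,4,6-trimethoxybenzaldehyde
Product: 4 2-(benzyloxy)-3,4,6-trimethoxybenzaldehyde
Conditions: BnBr, K2CO3, DMF, 60 °C
Reagents that add atoms: benzyl bromide, BrCc1ccccc1
Why: Williamson ether synthesis; warming in DMF overcomes the hydrogen bond of the phenol to the aldehyde, and there is no other acidic site.

**Step 4**
Reactants: 4 2-(benzyloxy)-3,4,6-trimethoxybenzaldehyde
Product: 5 (E)-2-(benzyloxy)-3,4,6-trimethoxybenzaldehyde oxime
Conditions: NH2OH·HCl, NaOAc, EtOH–H2O, 60 °C
Reagents that add atoms: hydroxylamine hydrochloride, NO.Cl
Why: Oxime condensation; the aldehyde is hindered but still reactive toward this small nucleophile, and the hydroxyl should settle anti to the aryl group.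

**Step 5**
Reactants: 5 (E)-2-(benzyloxy)-3,4,6-trimethoxybenzaldehyde oxime
Product: 6 2-(benzyloxy)-3,4,6-trimethoxybenzonitrile oxide
Conditions: PhI(OAc)2 (1.1 equiv), MeOH, CF3CO2H (cat.), 0 °C; cold aqueous NaHCO3 work-up, used at once
Reagents that add atoms: none
Why: Oxidative dehydrogenation of an aldoxime by a trivalent iodine reagent (ligand exchange at iodine, then loss of iodobenzene and acetic acid); no electrophilic halogen is present, so the activated C5–H of the ring should not be halogenated. The two ortho alkoxy groups shield the CNO carbon, which slows dimerisation to the furoxan and allows 6 to be handled as a discrete compound.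

**Step 6**
Reactants: 7 benzyloxyacetyl chloride
Product: 8 2-(benzyloxy)-N-methoxy-N-methylacetamide
Conditions: MeNHOMe·HCl, Et3N, CH2Cl2, 0 °C → rt
Reagents that add atoms: N,O-dimethylhydroxylamine hydrochloride, CNOC.Cl
Why: N-acylation of an amine by an acid chloride gives the Weinreb amide.

**Step 7**
Reactants: 9 5-bromo-1,2,3-trimethoxybenzene; 8 2-(benzyloxy)-N-methoxy-N-methylacetamide
Product: 11 2-(benzyloxy)-1-(3,4,5-trimethoxyphenyl)ethanone, via (3,4,5-trimethoxyphenyl)lithium 10 (not isolated)
Conditions: n-BuLi, THF, −78 °C; then 8, −78 → 0 °C; 1 M HCl
Reagents that add atoms: none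
Why: Bromine–lithium exchange followed by Weinreb ketone synthesis; the chelated tetrahedral adduct persists until the acidic quench, so a second addition to the ketone should not occur.

**Step 8**
Reactants: 11 2-(benzyloxy)-1-(3,4,5-trimethoxyphenyl)ethanone; 12 pyrrolidine
Product: 13 1-[(Z)-2-(benzyloxy)-1-(3,4,5-trimethoxyphenyl)ethenyl]pyrrolidine
Conditions: pyrrolidine (6 equiv), TiCl4 (0.55 equiv), toluene, 0 °C → rt; filtered under N2, volatiles and excess amine removed in vacuo, used crude
Reagents that add atoms: none
Why: TiCl4-mediated enamine condensation, in which the titanium reagent activates the aryl ketone and binds the water formed. Only the benzyloxymethyl carbon bears α-hydrogen, so a single regioisomer can form.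

**Step 9**
Reactants: 6 2-(benzyloxy)-3,4,6-trimethoxybenzonitrile oxide; 13 1-[(Z)-2-(benzyloxy)-1-(3,4,5-trimethoxyphenyl)ethenyl]pyrrolidine
Product: 15 4-(benzyloxy)-3-[2-(benzyloxy)-3,4,6-trimethoxyphenyl]-5-(3,4,5-trimethoxyphenyl)isoxazole, via 5-pyrrolidinyl-isoxazoline cycloadduct 14 (not isolated)
Conditions: 13 (1.3 equiv), CH2Cl2, 0 °C → rt; then 1 M HCl, THF, rt
Reagents that add atoms: none
Why: Nitrile oxide 6 is the 1,3-dipole and the electron-rich double bond of 13 the dipolarophile in a [3+2] cycloaddition, the established way from ketone enamines to isoxazoles. The enamine carbon bearing the benzyloxy group carries the larger HOMO coefficient and bonds to the electrophilic carbon of the dipole (the future C4–C3 bond), while the oxide oxygen bonds to the amine-bearing carbon (the future oxygen on C2). The five-membered ring is therefore closed in the cycloaddition itself, suprafacially on both partners or through a short-lived zwitterion, and not in a separate cyclisation. Cycloadduct 14 is an N,O-acetal at C5; mild acid ionises the C5–N bond, a cation stabilised by the ring oxygen and ring B, and loss of the C4 proton expels pyrrolidine and leaves aromatic isoxazole 15. The two sp3 centres of 14 are set by suprafacial addition to the enamine but are transient, so neither enamine geometry nor facial selectivity matters and 15 has no stereocentre. The selectivity needed is regiochemical, and it is secured by nitrogen being a stronger donor than the benzyloxy oxygen on the enamine double bond. Chemoselectivity against furoxan formation is secured by the two ortho alkoxy groups of 6, which allow near-stoichiometric use of the dipole at the price of a slower addition.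

**Step 10**
Reactants: 15 4-(benzyloxy)-3-[2-(benzyloxy)-3,4,6-trimethoxyphenyl]-5-(3,4,5-trimethoxyphenyl)isoxazole
Product: 17 3-hydroxy-5,7,8-trimethoxy-2-(3,4,5-trimethoxyphenyl)-4H-chromen-4-one, via ring-opened amino enone 16 (not isolated)
Conditions: H2 (1–3 atm), 10% Pd/C, EtOAc–EtOH, rt; filtered under N2; then 2 M HCl, EtOH, 70 °C
Reagents that add atoms: water, O
Why: Catalytic hydrogenolysis should cleave both benzyl ethers and the weak N–O bond (the known reductive opening of isoxazoles to β-amino enones) while no C2=C3 bond is yet present to be reduced. In acid the only free phenol adds to the aroyl carbonyl (6-exo-trig), dehydration forms the pyran ring, and hydrolysis of the C4 nitrogen releases ammonia and gives the aromatic pyranone. Because the other ortho oxygen is still a methyl ether, closure can only go through the oxygen next to C8.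

**Step 11**
Reactants: 17 3-hydroxy-5,7,8-trimethoxy-2-(3,4,5-trimethoxyphenyl)-4H-chromen-4-one
Product: 18 3,5-dihydroxy-7,8-dimethoxy-2-(3,4,5-trimethoxyphenyl)-4H-chromen-4-one (3,5-dihydroxy-7,8,3',4',5'-pentamethoxyflavone)
Conditions: BCl3 (3 equiv), CH2Cl2, −78 → 0 °C; then H2O–MeOH
Reagents that add atoms: none
Why: Chelation-controlled peri-demethylation; the C5 methoxy group is the only ether able to form a six-membered boron chelate with the C4 carbonyl, so at low temperature it should be cleaved ahead of the other five, and the mild, non-protic conditions avoid ring-opening isomerisation of the 5,7,8-pattern.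

## Compound list

1 | 1,2,3,5-tetramethoxybenzene | COc1cc(OC)c(OC)c(OC)c1 | starting material
2 | 2,3,4,6-tetramethoxybenzaldehyde | COc1cc(OC)c(C=O)c(OC)c1OC | intermediate
3 | 2-hydroxy-3,4,6-trimethoxybenzaldehyde | COc1cc(OC)c(C=O)c(O)c1OC | intermediate
4 | 2-(benzyloxy)-3,4,6-trimethoxybenzaldehyde | COc1cc(OC)c(C=O)c(OCc2ccccc2)c1OC | intermediate
5 | (E)-2-(benzyloxy)-3,4,6-trimethoxybenzaldehyde oxime | COc1cc(OC)c(/C=N/O)c(OCc2ccccc2)c1OC | intermediate
6 | 2-(benzyloxy)-3,4,6-trimethoxybenzonitrile oxide | COc1cc(OC)c(C#[N+][O-])c(OCc2ccccc2)c1OC | intermediate
7 | benzyloxyacetyl chloride | O=C(Cl)COCc1ccccc1 | starting material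
8 | 2-(benzyloxy)-N-methoxy-N-methylacetamide | CON(C)C(=O)COCc1ccccc1 | intermediate
9 | 5-bromo-1,2,3-trimethoxybenzene | COc1cc(Br)cc(OC)c1OC | starting material
10 | (3,4,5-trimethoxyphenyl)lithium | [Li]c1cc(OC)c(OC)c(OC)c1 | intermediate (not isolated)
11 | 2-(benzyloxy)-1-(3,4,5-trimethoxyphenyl)ethanone | COc1cc(C(=O)COCc2ccccc2)cc(OC)c1OC | intermediate
12 | pyrrolidine | C1CCNC1 | starting material
13 | 1-[(Z)-2-(benzyloxy)-1-(3,4,5-trimethoxyphenyl)ethenyl]pyrrolidine | COc1cc(/C(=C/OCc2ccccc2)N2CCCC2)cc(OC)c1OC | intermediate
14 | (4S*,5R*)-4-(benzyloxy)-3-[2-(benzyloxy)-3,4,6-trimethoxyphenyl]-5-(pyrrolidin-1-yl)-5-(3,4,5-trimethoxyphenyl)-4,5-dihydroisoxazole, racemic, benzyloxy and pyrrolidinyl cis | O1N=C(c2c(OC)cc(OC)c(OC)c2OCc2ccccc2)[C@H](OCc2ccccc2)[C@@]1(N1CCCC1)c1cc(OC)c(OC)c(OC)c1 | intermediate (not isolated)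
15 | 4-(benzyloxy)-3-[2-(benzyloxy)-3,4,6-trimethoxyphenyl]-5-(3,4,5-trimethoxyphenyl)isoxazole | COc1cc(-c2onc(-c3c(OCc4ccccc4)c(OC)c(OC)cc3OC)c2OCc2ccccc2)cc(OC)c1OC | intermediate
16 | (E)-3-amino-2-hydroxy-3-(2-hydroxy-3,4,6-trimethoxyphenyl)-1-(3,4,5-trimethoxyphenyl)prop-2-en-1-one, amino group cis to the ketone | COc1cc(C(=O)/C(O)=C(\N)c2c(O)c(OC)c(OC)cc2OC)cc(OC)c1OC | intermediate (not isolated)
17 | 3-hydroxy-5,7,8-trimethoxy-2-(3,4,5-trimethoxyphenyl)-4H-chromen-4-one | COc1cc(-c2oc3c(OC)c(OC)cc(OC)c3c(=O)c2O)cc(OC)c1OC | intermediate
18 | 3,5-dihydroxy-7,8-dimethoxy-2-(3,4,5-trimethoxyphenyl)-4H-chromen-4-one | COc1cc(-c2oc3c(OC)c(OC)cc(O)c3c(=O)c2O)cc(OC)c1OC | target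

## Step count and weakest steps

Total step count: 11. Longest linear sequence: 8 steps (steps 1 to 5, then 9, 10 and 11); the ring B branch (steps 6 to 8) joins at step 9.

**Step 9 (key step).** The most likely failure is a slow cycloaddition between a doubly ortho-substituted dipole and a trisubstituted enamine. That would let three side processes compete: hydrolysis of the enamine, addition of liberated or residual pyrrolidine to the dipole, and dimerisation of the dipole. Fallback: a stepwise anionic route that needs no amine. It sets out from ketone 11 and nitrile oxide 6. Ketone 11 is deprotonated with LiN(i-Pr)2 in THF at −78 °C and 6 is added. The enolate carbon adds to the carbon of the dipole and the oximate oxygen closes onto the ketone, giving (4S*,5R*)-4-(benzyloxy)-3-[2-(benzyloxy)-3,4,6-trimethoxyphenyl]-5-(3,4,5-trimethoxyphenyl)-4,5-dihydroisoxazol-5-ol F1, either diastereomer being usable. Dehydration with TsOH in toluene at reflux rejoins the route at isoxazole 15.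

**Step 2.** The ether cleavage may take place at the unflanked ortho oxygen or at both ortho oxygens, which would put the benzyl group on the wrong oxygen later. Fallback: the regiochemistry is decided in an alkylation instead. Setting out from 2, excess BCl3 in CH2Cl2 at room temperature cleaves both ortho ethers to 2,6-dihydroxy-3,4-dimethoxybenzaldehyde F2. One equivalent of MeI with K2CO3 in acetone should then methylate the unflanked, more accessible phenoxide and leave the doubly flanked, doubly hydrogen-bonded hydroxyl, returning to the route at 3.

**Step 5.** Oxidative attack on the very electron-rich ring, or loss of the dipole by dimerisation on concentration, may erode the supply of 6. Fallback: non-oxidative generation of the dipole. Setting out from aldehyde 4, oxidation with NaClO2 (NaH2PO4, 2-methyl-2-butene, t-BuOH–H2O) gives 2-(benzyloxy)-3,4,6-trimethoxybenzoic acid F3. Conversion to the acid chloride ((COCl)2, cat. DMF) and reaction with O-(tert-butyldiphenylsilyl)hydroxylamine and Et3N gives 2-(benzyloxy)-N-[(tert-butyldiphenylsilyl)oxy]-3,4,6-trimethoxybenzamide F4. Dehydration with Tf2O and Et3N in CH2Cl2 at −40 °C should release nitrile oxide 6, where the route is rejoined.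

**Step 10.** The three reductive events may not keep pace: the N–O bond may resist while the benzyl ethers fall, the amino enone may be reduced further, or the electron-rich amino enol may oxidise in air before ring closure. Fallback: the N–O cleavage is separated from the debenzylation. Setting out from 15, Mo(CO)6 in MeCN–H2O at reflux cleaves only the N–O bond to (E)-3-amino-2-(benzyloxy)-3-[2-(benzyloxy)-3,4,6-trimethoxyphenyl]-1-(3,4,5-trimethoxyphenyl)prop-2-en-1-one F5. A brief hydrogenolysis of the two benzyl ethers (H2, Pd/C, EtOAc) followed directly by 2 M HCl in EtOH at 70 °C rejoins the route at 17.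

**Step 11.** Boron may first tie up the 3-hydroxyl and the C4 carbonyl, which slows the peri cleavage and invites loss of the flanked methyl groups at C8 or C4' when the reaction is pushed. Fallback: the competing chelation site is blocked. Setting out from 17, acetylation (Ac2O, pyridine) gives 5,7,8-trimethoxy-4-oxo-2-(3,4,5-trimethoxyphenyl)-4H-chromen-3-yl acetate F6. AlCl3 in MeCN then cleaves the C5 ether through the only remaining carbonyl chelate to give 5-hydroxy-7,8-dimethoxy-4-oxo-2-(3,4,5-trimethoxyphenyl)-4H-chromen-3-yl acetate F7. Methanolysis (K2CO3, MeOH, under N2, 0 °C) removes the acetate and arrives at target 18.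

## Further compounds

F1 | step 9 | (4S*,5R*)-4-(benzyloxy)-3-[2-(benzyloxy)-3,4,6-trimethoxyphenyl]-5-(3,4,5-trimethoxyphenyl)-4,5-dihydroisoxazol-5-ol, racemic | O1N=C(c2c(OC)cc(OC)c(OC)c2OCc2ccccc2)[C@H](OCc2ccccc2)[C@@]1(O)c1cc(OC)c(OC)c(OC)c1
F2 | step 2 | 2,6-dihydroxy-3,4-dimethoxybenzaldehyde | COc1cc(O)c(C=O)c(O)c1OC
F3 | step 5 | 2-(benzyloxy)-3,4,6-trimethoxybenzoic acid | COc1cc(OC)c(C(=O)O)c(OCc2ccccc2)c1OC
F4 | step 5 | 2-(benzyloxy)-N-[(tert-butyldiphenylsilyl)oxy]-3,4,6-trimethoxybenzamide | COc1cc(OC)c(C(=O)NO[Si](c2ccccc2)(c2ccccc2)C(C)(C)C)c(OCc2ccccc2)c1OC
F5 | step 10 | (E)-3-amino-2-(benzyloxy)-3-[2-(benzyloxy)-3,4,6-trimethoxyphenyl]-1-(3,4,5-trimethoxyphenyl)prop-2-en-1-one | COc1cc(C(=O)/C(OCc2ccccc2)=C(\N)c2c(OCc3ccccc3)c(OC)c(OC)cc2OC)cc(OC)c1OC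
F6 | step 11 | 5,7,8-trimethoxy-4-oxo-2-(3,4,5-trimethoxyphenyl)-4H-chromen-3-yl acetate | COc1cc(-c2oc3c(OC)c(OC)cc(OC)c3c(=O)c2OC(C)=O)cc(OC)c1OC
F7 | step 11 | 5-hydroxy-7,8-dimethoxy-4-oxo-2-(3,4,5-trimethoxyphenyl)-4H-chromen-3-yl acetate | COc1cc(-c2oc3c(OC)c(OC)cc(O)c3c(=O)c2OC(C)=O)cc(OC)c1OC
A1 | alternative 1 | 3-iodo-7,8-dimethoxy-4-oxo-2-(3,4,5-trimethoxyphenyl)-4H-chromen-5-yl methanesulfonate | O=c1c(I)c(-c2cc(OC)c(OC)c(OC)c2)oc2c(OC)c(OC)cc(OS(C)(=O)=O)c12
A2 | alternative 1 | 3,4,5-trimethoxy-2-[3-(3,4,5-trimethoxyphenyl)prop-2-ynoyl]phenyl methanesulfonate | COc1cc(C#CC(=O)c2c(OS(C)(=O)=O)cc(OC)c(OC)c2OC)cc(OC)c1OC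
A3 | alternative 2 | 5,8-dihydroxy-7-methoxy-3-(methoxymethoxy)-2-(3,4,5-trimethoxyphenyl)-4H-chromen-4-one | O=c1c(OCOC)c(-c2cc(OC)c(OC)c(OC)c2)oc2c(O)c(OC)cc(O)c12
A4 | alternative 2 | 6-(1-hydroxy-2-methoxy-4-oxocyclobut-2-en-1-yl)-3-(methoxymethoxy)-2-(3,4,5-trimethoxyphenyl)-4H-pyran-4-one, racemic, one enantiomer drawn | COCOc1c(-c2cc(OC)c(OC)c(OC)c2)oc(cc1=O)[C@]1(O)C(OC)=CC1=O
A5 | alternative 3 | 3,5-bis(benzyloxy)-7,8-dimethoxy-2-(3,4,5-trimethoxyphenyl)-4H-chromen-4-one | O=c1c(OCc2ccccc2)c(-c2cc(OC)c(OC)c(OC)c2)oc2c(OC)c(OC)cc(OCc3ccccc3)c12
A6 | alternative 3 | (E)-2-(benzyloxy)-3-[5-(benzyloxy)-2,3-dimethoxyphenoxy]-3-(3,4,5-trimethoxyphenyl)prop-2-enoic acid | OC(=O)/C(OCc1ccccc1)=C(\Oc1cc(OCc2ccccc2)cc(OC)c1OC)c1cc(OC)c(OC)c(OC)c1
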